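**Retrosynthetic overview**

1. Target ⇐ hydroxyl-directed epoxidation of a C8=C14 methylene, acetonide removal, O6 isovalerate and directed reduction of a C6 ketone; the methylene comes from a C8 methyl by dehydrogenation and deconjugation.
2. Five-membered ring ⇐ formal [3+2] cycloaddition of cyclopropyl ketone 11 with 3-methylbut-1-yne (C2–C3 and C4–C5 in one operation), then Markovnikov hydration at C4 and epimerisation at C5 to the trans ring fusion.
3. Enabling feature: in the cis-fused bicyclo[5.1.0]octan-2-one 11 the cyclopropane bond C5–C2 (absent from the target) is exocyclic to the seven-membered ring and adjacent to the C6 carbonyl, so the C6 ketyl opens it and leaves C2 as a radical three atoms from the enolate carbon C5; the same cyclopropane fixes C1.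
4. Cyclopropane ⇐ hydroxyl-directed Simmons–Smith reaction on a C6 allylic alcohol; absolute configuration ⇐ chiral lithium amide desymmetrisation of a meso cycloheptanone.
5. Seven-membered ring first ⇐ oxyallyl (4+3) cycloaddition with (2E,4E)-hexa-2,4-diene, then cis-dihydroxylation; ring order: seven, three (temporary), five, epoxide.

Key step: step 9

Numbering (daucane): C1 quaternary carbon with methyl C15; C2, C3 ring CH2; C4 carbinol carbon with isopropyl; C5 ring-fusion CH; C6 ester carbon; C7 CH2; C8 epoxide carbon with C14; C9, C10 carbinol carbons. β is the face of the seven-membered ring that carries C15, α the other face. The same numbers are used for the carbons of the intermediates that become these atoms.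

Remark: the sense of induction of the chiral lithium amide in step 4 is to be established on the first run.

**Route**

Step 1
Reactants: 1 (2E,4E)-hexa-2,4-diene; 2 1,1,3,3-tetrabromoacetone
Product: 4 cis-3,6-dimethylcyclohept-4-en-1-one (meso; C6 ketone, C9=C10 alkene, methyls on C1 and C8 both β), via dibromo cycloadduct 3 (not isolated)
Conditions: Fe2(CO)9, benzene, 60 °C; then Zn–Cu couple, NH4Cl, MeOH, rt
Reagents that add atoms: none
Why: Oxyallyl cation (4+3) cycloaddition of the iron-bound dibromo-oxyallyl species across the s-cis diene should place the two methyls of the E,E-diene cis (suprafacial addition), and zinc then removes both α-bromines.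

Step 2
Reactants: 4
Product: 5 meso 9α,10α-dihydroxy ketone (4,5-dihydroxy-3,6-dimethylcycloheptan-1-one, hydroxyls cis to each other and trans to both methyls)
Conditions: OsO4 (2 mol %), NMO, acetone/H2O, rt
Reagents that add atoms: N-methylmorpholine N-oxide (C[N+]1([O-])CCOCC1); osmium tetroxide (O=[Os](=O)(=O)=O)
Why: Upjohn dihydroxylation should occur on the alkene face anti to the two flanking allylic methyls, which sets C9 and C10 relative to the methyls.

Step 3
Reactants: 5
Product: 6 meso acetonide ketone (9α,10α-isopropylidenedioxy)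
Conditions: 2,2-dimethoxypropane, PPTS (cat.), acetone, rt
Reagents that add atoms: 2,2-dimethoxypropane (COC(C)(C)OC)
Why: Acid-catalysed transketalisation of a cis-1,2-diol to the dioxolane, with no stereocentre touched.

Step 4
Reactants: 6
Product: 7 trimethylsilyl enol ether (C5=C6, single enantiomer)
Conditions: C2-symmetric bis(1-phenylethyl)amine (the enantiomer that delivers 7), n-BuLi, LiCl, THF, −78 °C; then 6, TMSCl, −100 °C
Reagents that add atoms: chlorotrimethylsilane (C[Si](C)(C)Cl)
Why: Enantioselective deprotonation of a meso ketone by a chiral lithium amide with in-flask silyl quench distinguishes the enantiotopic methylenes C5 and C7 and so fixes the absolute configuration of all later centres.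

Step 5
Reactants: 7
Product: 8 enone (C6 ketone, C5=C1 alkene bearing C15; C8 methyl β; acetonide α)
Conditions: Pd(OAc)2 (10 mol %), O2 (1 atm), DMSO, rt
Reagents that add atoms: none
Why: Saegusa–Ito oxidation through the oxa-π-allyl palladium species and β-hydride loss from C1 gives the enone without touching C8, C9 or C10.

Step 6
Reactants: 8
Product: 9 6α-allylic alcohol (hydroxyl cis to the acetonide oxygens)
Conditions: NaBH4, CeCl3·7H2O, MeOH, −78 °C
Reagents that add atoms: none
Why: Luche 1,2-reduction should deliver hydride to the convex face away from the cis-fused dioxolane, giving the alcohol 1,4-cis to the C10 oxygen.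

Step 7
Reactants: 9
Product: 10 cyclopropyl carbinol (cyclopropane C1–C2–C5 on the α face, C15 β, 6α-OH)
Conditions: Et2Zn, CH2I2, CH2Cl2, 0 °C to rt
Reagents that add atoms: diiodomethane (ICI)
Why: Hydroxyl-directed Simmons–Smith cyclopropanation (Furukawa variant) delivers the methylene from the zinc alkoxide at O6, assisted by the C10 acetal oxygen, to the α face of C5=C1 and so sets C1 (and C5).

Step 8
Reactants: 10
Product: 11 cyclopropyl ketone (cis-fused bicyclo[5.1.0]octan-2-one; C6 ketone, C2 methylene α)
Conditions: Dess–Martin periodinane, NaHCO3, CH2Cl2, rt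
Reagents that add atoms: none
Why: Dess–Martin oxidation of the secondary cyclopropyl carbinol under buffered conditions leaves the acetonide and the cyclopropane intact.

Step 9
Reactants: 11; 12 3-methylbut-1-yne
Product: 13 cis-fused cyclopentene ketone (9α,10α-isopropylidenedioxy-5βH-dauc-3-en-6-one, C8 methyl β)
Conditions: SmI2 (20 mol %), Sm powder (20 mol %), 12 (8 equiv), THF, 55 °C, sealed tube
Reagents that add atoms: none
Why: Proposed new method: divalent samarium reduces the C6 ketone to a ketyl, whose β-scission of the exocyclic cyclopropane bond C5–C2 gives a primary C2 radical and a trivalent samarium enolate (C5=C6); C2 adds to the terminal carbon of 12 (C2–C3), the vinyl radical at C4 closes on C5 (C4–C5), and the new ketyl returns its electron so that SmI2 turns over. The closest known reaction type is the SmI2-catalysed radical-relay formal [3+2] cycloaddition of alkyl cyclopropyl ketones with alkynes; new here are the bicyclo[5.1.0]octan-2-one carrying a methyl on the internal cyclopropane carbon and the unactivated aliphatic alkyne. The five-membered ring closes by 5-exo-trig attack of the vinyl radical on the enolate carbon. C5 is the only new stereocentre and is set by the tether, since C4 can reach C5 only on the face that carries C2, which gives the cis ring fusion; C1 is untouched. The step needs cleavage of C5–C2 and not C5–C1, which the ring fusion should secure by holding C5–C1 near the carbonyl plane and C5–C2 in overlap with the ketyl, helped by faster alkyne capture of the unhindered primary radical under reversible ring opening. It also needs alkyne capture ahead of hydrogen abstraction, for which 12 is used in large excess.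

Step 10
Reactants: 13
Product: 14 cis-fused β-hydroxy ketone (4β-hydroxy-9α,10α-isopropylidenedioxy-5βH-daucan-6-one; hydroxyl cis to C15 and H5)
Conditions: Mn(dpm)3 (10 mol %), PhSiH3, O2 (1 atm), i-PrOH/CH2Cl2, 0 °C to rt
Reagents that add atoms: dioxygen (O=O)
Why: Mukaiyama hydration places hydrogen on C3 and traps the tertiary C4 radical with oxygen on the convex face of the cis-fused bicycle, anti to C6 on C5, which should set C4 with the hydroxyl cis to C15.

Step 11
Reactants: 14
Product: 15 trans-fused β-hydroxy ketone (4β-hydroxy-9α,10α-isopropylidenedioxy-5αH-daucan-6-one)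
Conditions: DBU, toluene, 60 °C
Reagents that add atoms: none
Why: Base-mediated epimerisation at C5 (α to the C6 ketone) should favour the trans ring fusion, which moves the isopropyl group from cis to trans with respect to C6 and allows an O4–H···O=C6 hydrogen bond.

Step 12
Reactants: 15
Product: 16 enone (C6 ketone, C7=C8 alkene bearing C14)
Conditions: IBX, DMSO/fluorobenzene, 70 °C
Reagents that add atoms: none
Why: IBX dehydrogenation can only desaturate C7–C8 because both neighbours of C5 are quaternary, and it erases the temporary C8 stereocentre.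

Step 13
Reactants: 16
Product: 18 β,γ-unsaturated ketone (4β-hydroxy-9α,10α-isopropylidenedioxydauc-8(14)-en-6-one), via bis-silyl dienol ether 17 (not isolated)
Conditions: TMSOTf, Et3N, CH2Cl2, 0 °C; then TBAF, AcOH, THF, −78 °C
Reagents that add atoms: none
Why: Soft enolisation removes an accessible C14 hydrogen of the O-silylated enone (C5–H is shielded by two quaternary neighbours) to give the linear dienol ether, and fluoride then releases the dienolate, which is protonated kinetically at C7 (deconjugative α-protonation) while the tertiary silyl ether is also cleaved.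

Step 14
Reactants: 18
Product: 19 4β,6α-diol (9α,10α-isopropylidenedioxydauc-8(14)-ene-4β,6α-diol)
Conditions: Me4NBH(OAc)3, MeCN/AcOH, −25 °C
Reagents that add atoms: none
Why: Evans–Saksena hydroxyl-directed reduction delivers hydride from the boron bound at O4 to the β face of C6, which should set C6 as the α-alcohol (1,3-anti).

Step 15
Reactants: 19
Product: 20 6α-isovalerate (4β-hydroxy-9α,10α-isopropylidenedioxydauc-8(14)-en-6α-yl 3-methylbutanoate)
Conditions: isovaleric anhydride, Et3N, DMAP (cat.), CH2Cl2, rt
Reagents that add atoms: 3-methylbutanoic anhydride (CC(C)CC(=O)OC(=O)CC(C)C)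
Why: DMAP-catalysed acylation (Steglich-type) esterifies the secondary C6 alcohol while the tertiary C4 alcohol stays free.

Step 16
Reactants: 20
Product: 21 triol ester (6α-(3-methylbutanoyloxy)dauc-8(14)-ene-4β,9α,10α-triol)
Conditions: AcOH/H2O (4:1), 45 °C
Reagents that add atoms: none
Why: Mild acid hydrolysis of the acetonide frees the cis-diol without affecting the ester, the tertiary alcohol or the exocyclic alkene.

Step 17
Reactants: 21
Product: 22 target (8α,14-epoxy-6α-(3-methylbutanoyloxy)daucane-4β,9α,10α-triol)
Conditions: VO(acac)2 (5 mol %), t-BuOOH, CH2Cl2, 0 °C to rt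
Reagents that add atoms: tert-butyl hydroperoxide (CC(C)(C)OO)
Why: Vanadium-catalysed hydroxyl-directed epoxidation delivers oxygen from the allylic 9α-hydroxyl to the α face of the C8=C14 alkene, which sets C8.

**Compound list**

1 | (2E,4E)-hexa-2,4-diene | C/C=C/C=C/C | starting material
2 | 1,1,3,3-tetrabromoacetone | BrC(Br)C(=O)C(Br)Br | starting material
3 | 2,7-dibromo-cis-3,6-dimethylcyclohept-4-en-1-one (bromide epimers) | O=C1C(Br)[C@H](C)C=C[C@H](C)C1Br | intermediate
4 | cis-3,6-dimethylcyclohept-4-en-1-one (meso) | O=C1C[C@H](C)C=C[C@H](C)C1 | intermediate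
5 | meso 4,5-dihydroxy-3,6-dimethylcycloheptan-1-one (hydroxyls cis, trans to both methyls) | O=C1C[C@H](C)[C@@H](O)[C@@H](O)[C@H](C)C1 | intermediate
6 | acetonide of 5 (meso) | O=C1C[C@H](C)[C@H]2OC(C)(C)O[C@H]2[C@H](C)C1 | intermediate
7 | trimethylsilyl enol ether of 6 (C5=C6) | C1=C(O[Si](C)(C)C)C[C@H](C)[C@H]2OC(C)(C)O[C@H]2[C@@H]1C | intermediate
8 | enone (C6 ketone, C5=C1; C8 methyl β; acetonide α) | O=C1C[C@H](C)[C@H]2OC(C)(C)O[C@H]2C(C)=C1 | intermediate
9 | 6α-allylic alcohol | O[C@H]1C[C@H](C)[C@H]2OC(C)(C)O[C@H]2C(C)=C1 | intermediate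
10 | cyclopropyl carbinol (α-cyclopropane C1–C2–C5, 6α-OH) | O[C@H]1C[C@H](C)[C@H]2OC(C)(C)O[C@H]2[C@@]3(C)C[C@@H]13 | intermediate
11 | cyclopropyl ketone (cis-fused bicyclo[5.1.0]octan-2-one core) | O=C1C[C@H](C)[C@H]2OC(C)(C)O[C@H]2[C@@]3(C)C[C@@H]13 | intermediate
12 | 3-methylbut-1-yne | CC(C)C#C | starting material
13 | 9α,10α-isopropylidenedioxy-5βH-dauc-3-en-6-one (cis-fused) | O=C1C[C@H](C)[C@H]2OC(C)(C)O[C@H]2[C@@]3(C)CC=C(C(C)C)[C@@H]13 | intermediate
14 | 4β-hydroxy-9α,10α-isopropylidenedioxy-5βH-daucan-6-one (cis-fused) | O=C1C[C@H](C)[C@H]2OC(C)(C)O[C@H]2[C@@]3(C)CC[C@@](O)(C(C)C)[C@@H]13 | intermediate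
15 | 4β-hydroxy-9α,10α-isopropylidenedioxy-5αH-daucan-6-one (trans-fused) | O=C1C[C@H](C)[C@H]2OC(C)(C)O[C@H]2[C@@]3(C)CC[C@@](O)(C(C)C)[C@H]13 | intermediate
16 | 4β-hydroxy-9α,10α-isopropylidenedioxydauc-7-en-6-one | O=C1C=C(C)[C@H]2OC(C)(C)O[C@H]2[C@@]3(C)CC[C@@](O)(C(C)C)[C@H]13 | intermediate
17 | bis(trimethylsilyl) dienol ether (C6=C7, C8=C14, O4-silyl) | C[Si](C)(C)OC1=CC(=C)[C@H]2OC(C)(C)O[C@H]2[C@@]3(C)CC[C@@](O[Si](C)(C)C)(C(C)C)[C@H]13 | intermediate
18 | 4β-hydroxy-9α,10α-isopropylidenedioxydauc-8(14)-en-6-one | O=C1CC(=C)[C@H]2OC(C)(C)O[C@H]2[C@@]3(C)CC[C@@](O)(C(C)C)[C@H]13 | intermediate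
19 | 9α,10α-isopropylidenedioxydauc-8(14)-ene-4β,6α-diol | O[C@H]1CC(=C)[C@H]2OC(C)(C)O[C@H]2[C@@]3(C)CC[C@@](O)(C(C)C)[C@H]13 | intermediate
20 | 6α-isovalerate of 19 | CC(C)CC(=O)O[C@H]1CC(=C)[C@H]2OC(C)(C)O[C@H]2[C@@]3(C)CC[C@@](O)(C(C)C)[C@H]13 | intermediate
21 | 6α-(3-methylbutanoyloxy)dauc-8(14)-ene-4β,9α,10α-triol | CC(C)CC(=O)O[C@H]1CC(=C)[C@@H](O)[C@@H](O)[C@@]2(C)CC[C@@](O)(C(C)C)[C@H]12 | intermediate
22 | 8α,14-epoxy-6α-(3-methylbutanoyloxy)daucane-4β,9α,10α-triol (CNP0307265.1) | CC(C)CC(=O)O[C@H]1C[C@]2(CO2)[C@@H](O)[C@@H](O)[C@@]2(C)CC[C@@](O)(C(C)C)[C@H]12 | target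

**Step count and risks**

Total step count: 17. Longest linear sequence: 17 steps (from 1 and 2 to 22).

Steps most likely to fail:

1. Step 9. The ketyl may open the endocyclic C5–C1 bond (giving the tertiary radical and a ring-expanded enolate), or the C2 radical may be lost by hydrogen abstraction or reduction before it meets the alkyne; the adduct may also epimerise at C5 before hydration. Fallback by known reactions, setting out from 11: homoconjugate opening of the cyclopropane with sodium benzeneselenolate (PhSeNa, 18-crown-6, THF; SN2 attack at the unhindered methylene C2) with in-flask trapping of the C5=C6 enolate by TBSCl should give the selenide silyl enol ether F1. Radical alkynylation of the C2–Se bond with (3-methylbut-1-yn-1-yl) phenyl sulfone (Bu3SnSnBu3, hν, benzene) should give the alkynyl silyl enol ether F2. Gold-catalysed Conia-ene-type 5-endo-dig cyclisation of the silyl enol ether onto the alkyne ([(JohnPhos)Au(NCMe)]SbF6, CH2Cl2/MeOH) closes C4–C5 on the face of C2 and comes back to the route at 13.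

2. Step 11. The free aldol may undergo retro-aldol cleavage of C4–C5 and re-close to other diastereomers, or equilibration may stall at the hindered C5–H. Fallback, setting out from 14: the tertiary hydroxyl is silylated (TESOTf, 2,6-lutidine) to the cis-fused silyl ether F3, which cannot cleave and can be equilibrated with a stronger base (KOt-Bu, t-BuOH/THF) to the trans-fused silyl ether F4, still driven by the isopropyl group moving away from C6. Desilylation (TBAF, THF) comes back to the route at 15.

3. Step 13. Enolisation may go toward C5 (with loss of the ring-fusion configuration on reprotonation), or the dienolate may be protonated at C14 and return the conjugated enone. Fallback, setting out from 16: radical bromination of the C14 methyl (NBS, AIBN, PhCF3, 80 °C) should give the γ-bromo enone F5. Reduction with zinc in AcOH/THF at 0 °C forms the zinc dienolate without any base and protonates it at C7 (the classic reductive deconjugation of γ-bromo enones), and comes back to the route at 18.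

Further compounds
F1 | step 9 | tert-butyldimethylsilyl enol ether (C5=C6) with phenylselanylmethyl (C2) and C15 on C1 | C1=C(O[Si](C)(C)C(C)(C)C)C[C@H](C)[C@H]2OC(C)(C)O[C@H]2[C@@]1(C)C[Se]c1ccccc1
F2 | step 9 | tert-butyldimethylsilyl enol ether (C5=C6) with 4-methylpent-2-yn-1-yl (C2–C3≡C4–isopropyl) and C15 on C1 | C1=C(O[Si](C)(C)C(C)(C)C)C[C@H](C)[C@H]2OC(C)(C)O[C@H]2[C@@]1(C)CC#CC(C)C
F3 | step 11 | O4-triethylsilyl ether of 14 (cis-fused) | O=C1C[C@H](C)[C@H]2OC(C)(C)O[C@H]2[C@@]3(C)CC[C@@](O[Si](CC)(CC)CC)(C(C)C)[C@@H]13
F4 | step 11 | O4-triethylsilyl ether of 15 (trans-fused) | O=C1C[C@H](C)[C@H]2OC(C)(C)O[C@H]2[C@@]3(C)CC[C@@](O[Si](CC)(CC)CC)(C(C)C)[C@H]13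
F5 | step 13 | 14-bromo derivative of 16 (γ-bromo enone) | O=C1C=C(CBr)[C@H]2OC(C)(C)O[C@H]2[C@@]3(C)CC[C@@](O)(C(C)C)[C@H]13
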